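**Plan**
- **Cuts.** After removal of the helper groups (four Cl, three benzyl, three pivaloyl), one operation cuts the carbinol C–O bond, the indane C3–C3a bond and the indane C1–C2 bond. This gives a resveratrol-type and an ε-viniferin-type 4-hydroxystilbene. The latter is cut at its aryl–vinyl bond (Heck) and at the dihydrobenzofuran C2–C3 bond (carbene C–H insertion), back to a benzophenone.
- **Enabling feature.** Indane C3 and the carbinol carbon flank the C1–C2 bond, and each carries a 4-hydroxyphenyl group, so both are latent p-quinone methide carbons. C3a of resorcinol ring A (the benzo ring of the indane) lies ortho to O4 and para to O6, and it closes a five-membered ring onto C3.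
- **Forward order.** Benzophenone, then the dihydrobenzofuran ring (its benzo ring is ring B), then two Heck reactions, then oxidative union of the two stilbenes, in which the cyclopentane ring of the indane closes last, then two deprotections.
- **Stereochemistry.** Benzofuran C3 comes from a chiral rhodium carboxylate and C2 from acid equilibration to trans. Indane C1, C2, C3 and the carbinol carbon arise in the key step, controlled by the aryl group on benzofuran C3, the all-trans preference of the indane and allylic strain.
- **Helpers.** Chlorine ortho to the two reacting phenols blocks ortho coupling, makes only these OH groups acidic and oxidisable, and tames the carbinol. The pivalates switch off the arenes that could compete with ring A.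

Key step: step 12

Assumption: One enantiomer of Rh2(PTAD)4 is taken to give the (3R) series in step 6; the sense of induction is to be established on the first run.

Step 1
Reactants: 1 1-bromo-3,5-dimethoxybenzene; 2 3,5-dimethoxybenzoyl chloride
Product: 3 (2-bromo-4,6-dimethoxyphenyl)(3,5-dimethoxyphenyl)methanone
Conditions: Bi(OTf)3 (10 mol %), MeNO2, 50 °C
Reagents that add atoms: none
Why: Metal-triflate-catalysed Friedel-Crafts acylation should attack the position para to one methoxy group and ortho to the other (next to Br) rather than the position between the two methoxy groups, as is usual for 5-substituted resorcinol dimethyl ethers.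

Step 2
Reactants: 3 (2-bromo-4,6-dimethoxyphenyl)(3,5-dimethoxyphenyl)methanone
Product: 4 (2-bromo-4,6-dihydroxyphenyl)(3,5-dihydroxyphenyl)methanone
Conditions: BBr3, CH2Cl2, -78 °C to 23 °C; H2O
Reagents that add atoms: none
Why: Lewis acid cleavage of aryl methyl ethers (BBr3 demethylation) should free all four phenols while the aryl bromide and the diaryl ketone stay untouched.

Step 3
Reactants: 4 (2-bromo-4,6-dihydroxyphenyl)(3,5-dihydroxyphenyl)methanone
Product: 5 [2-bromo-6-hydroxy-4-(methoxymethoxy)phenyl][3,5-bis(methoxymethoxy)phenyl]methanone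
Conditions: MOMCl (3.1 equiv), K2CO3, acetone, 0 °C to 23 °C
Reagents that add atoms: chloromethyl methyl ether, COCCl
Why: In this Williamson-type O-alkylation the phenol ortho to the ketone is held in an intramolecular hydrogen bond and is hindered, so the three other phenols should be etherified selectively.

Step 4
Reactants: 5 [2-bromo-6-hydroxy-4-(methoxymethoxy)phenyl][3,5-bis(methoxymethoxy)phenyl]methanone; 6 4-(benzyloxy)benzyl chloride
Product: 7 [2-{[4-(benzyloxy)phenyl]methoxy}-6-bromo-4-(methoxymethoxy)phenyl][3,5-bis(methoxymethoxy)phenyl]methanone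
Conditions: K2CO3, NaI (cat.), DMF, 60 °C
Reagents that add atoms: none
Why: Williamson ether synthesis under more forcing conditions should alkylate the remaining chelated phenol and bring in the benzylic CH2 that becomes benzofuran C2.

Step 5
Reactants: 7 [2-{[4-(benzyloxy)phenyl]methoxy}-6-bromo-4-(methoxymethoxy)phenyl][3,5-bis(methoxymethoxy)phenyl]methanone
Product: 8 hydrazone of ketone 7
Conditions: N2H4·H2O (excess), AcOH (cat.), n-BuOH, 110 °C
Reagents that add atoms: hydrazine, NN
Why: Hydrazone condensation with a large excess of hydrazine and heat should overcome the two ortho substituents, and the electron-rich ring disfavours displacement of bromide.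

Step 6
Reactants: 8 hydrazone of ketone 7
Product: 10 (2S,3R)-cis-2,3-diaryl-4-bromo-2,3-dihydrobenzofuran tris(MOM ether), via diaryldiazomethane 9 (not isolated)
Conditions: MnO2, CH2Cl2, 23 °C, filter; Rh2(PTAD)4 (1 mol %, the enantiomer that gives the (3R) series), CH2Cl2, 0 °C
Reagents that add atoms: none
Why: Oxidation of the hydrazone to the diazo compound, followed by enantioselective intramolecular 1,5 C–H insertion of the donor/donor rhodium carbene into the doubly activated benzylic ether C–H, should close the ring, with the chiral carboxylate ligands setting C3 and the concerted insertion giving the 2,3-cis product.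

Step 7
Reactants: 10 (2S,3R)-cis-2,3-diaryl-4-bromo-2,3-dihydrobenzofuran tris(MOM ether)
Product: 11 (2R,3R)-2-[4-(benzyloxy)phenyl]-4-bromo-3-(3,5-dihydroxyphenyl)-2,3-dihydro-1-benzofuran-6-ol
Conditions: HCl (1.25 M in MeOH), CH2Cl2, 40 °C
Reagents that add atoms: none
Why: Acid-catalysed acetal exchange should remove the three MOM groups, while reversible ionisation of the C2–O bond to the 4-benzyloxybenzyl cation epimerises C2 to the more stable 2,3-trans isomer and leaves C3 untouched.

Step 8
Reactants: 11 (2R,3R)-2-[4-(benzyloxy)phenyl]-4-bromo-3-(3,5-dihydroxyphenyl)-2,3-dihydro-1-benzofuran-6-ol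
Product: 12 tris(pivalate) of 11
Conditions: PivCl (3.3 equiv), Et3N, DMAP (cat.), CH2Cl2, 0 °C to 23 °C
Reagents that add atoms: pivaloyl chloride, CC(C)(C)C(Cl)=O
Why: DMAP-catalysed esterification should convert the three resorcinol-type phenols into robust electron-withdrawing esters that later deactivate ring B and the 3-aryl ring.

Step 9
Reactants: 13 3,5-dichloro-4-hydroxybenzaldehyde
Product: 14 2,6-dichloro-4-vinylphenol
Conditions: MePPh3Br, KOtBu (2.2 equiv), THF, 0 °C to 23 °C
Reagents that add atoms: methyltriphenylphosphonium bromide, C[P+](c1ccccc1)(c1ccccc1)c1ccccc1.[Br-]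
Why: Wittig methylenation should proceed with the phenol carried as its phenoxide by the second equivalent of base.

Step 10
Reactants: 12 tris(pivalate) of 11; 14 2,6-dichloro-4-vinylphenol
Product: 15 ε-viniferin-type (E)-stilbene with a free 2,6-dichlorophenol
Conditions: Pd(OAc)2 (5 mol %), P(o-tol)3, Et3N, DMF, 95 °C
Reagents that add atoms: none
Why: In this Heck reaction oxidative addition should select the C–Br bond over the hindered, electron-rich C–Cl bonds, and syn insertion followed by syn β-hydride elimination gives the E alkene.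

Step 11
Reactants: 16 1,3-bis(benzyloxy)-5-bromobenzene; 14 2,6-dichloro-4-vinylphenol
Product: 17 4-{(E)-2-[3,5-bis(benzyloxy)phenyl]ethenyl}-2,6-dichlorophenol
Conditions: Pd(OAc)2 (2 mol %), P(o-tol)3, Et3N, DMF, 95 °C
Reagents that add atoms: none
Why: The same chemoselective Heck reaction should give the resveratrol-type E-stilbene with ring A kept electron-rich as its bis(benzyl ether).

Step 12
Reactants: 15 ε-viniferin-type (E)-stilbene with a free 2,6-dichlorophenol; 17 4-{(E)-2-[3,5-bis(benzyloxy)phenyl]ethenyl}-2,6-dichlorophenol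
Product: 20 protected indanyl carbinol (indane 1S,2R,3S; carbinol S; benzofuran 2R,3R), via bis(quinone methide) 18 (not isolated), via indanyl quinone methide 19 (not isolated)
Conditions: 17 (4 equiv), Ag2O (2.6 equiv), 4 Å MS, CH2Cl2, 23 °C, dark; filter under Ar; BF3·OEt2 (0.3 equiv), -78 °C; then H2O–THF, -78 to -20 °C
Reagents that add atoms: water, O
Why: Ag2O oxidises the two acidic 2,6-dichlorophenols, the only free OH groups present, to phenoxyl radicals that carry much of their spin on the stilbene carbon next to ring A or ring B and, with both ortho positions chlorinated, pair carbon to carbon to bis(quinone methide) 18; catalytic BF3·OEt2 then lets an ortho carbon of the dibenzyloxyphenyl ring A add to the methide carbon of the benzofuranyl half (19), and water adds 1,6 to the methide that is left (20). The closest known reaction type is the oxidative 8-8' dimerisation of ortho-blocked 4-hydroxystilbenes to bis(quinone methides) followed by Lewis acid Friedel-Crafts closure to 1,2,3-trisubstituted indanes, together with the capture of such methides by water when 4-hydroxystilbenes are oxidised in aqueous media. The one ring closed, the cyclopentane ring of the indane, forms by 5-exo-trig Friedel-Crafts attack of the arene carbon on the exocyclic methide carbon. Indane C2 is set by approach of the partner radical to the face of the planar benzofuranyl radical opposite to the aryl group on benzofuran C3 (styryl arm turned toward C5-H), C1 by the unlike pairing that keeps rings A and B anti and alone can close to a 1,2-trans indane, C3 by an envelope transition state that places its aryl group trans to ring B, and the carbinol carbon by attack of water on the conformer in which C1-H eclipses the methide plane (allylic strain), from the side of the flat ring A and away from C2 and the C3 aryl group. Cross-coupling of the valuable partner 15 is secured by the excess of 17 and by the weak central C–C bond of such dimers, which should reopen at ambient temperature and let mismatched pairs re-sort before the acid is added, and regioselectivity is secured by the pivalates, which leave ring A as the only arene whose reacting carbon is ortho and para to two ether oxygens, whereas ring B (isomeric indane) and the 3,5-bis(pivaloyloxy)phenyl ring (seven-membered ring) are switched off. Loss of the C1 proton from 19 is held back by the low temperature and the absence of base, and the chlorine atoms make the methides electrophilic enough for catalytic acid under these conditions.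

Step 13
Reactants: 20 protected indanyl carbinol
Product: 21 tris(benzyl ether) tetrachloride of the target
Conditions: K2CO3, MeOH–THF, 23 °C, Ar; aq. NH4Cl
Reagents that add atoms: none
Why: Base-mediated transesterification (methanolysis) should cleave the three aryl pivalates, while the weakly donating dichlorophenoxides do not expel the benzylic hydroxyl group and the O-benzylated 2-aryl group keeps the dihydrobenzofuran closed.

Step 14
Reactants: 21 tris(benzyl ether) tetrachloride of the target
Product: 22 target CNP0175860.1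
Conditions: H2 (1 atm), 10% Pd/C, Et3N, MeOH–THF, 23 °C
Reagents that add atoms: none
Why: Heterogeneous catalytic hydrogenolysis should cleave the three aryl benzyl ethers, amine-promoted hydrodechlorination should remove the four chlorine atoms, and the base keeps the medium free of HCl so that the benzylic carbinol and the benzofuran C2–O bond are retained with all six stereocenters unchanged.

**Compound list**
1 | 1-bromo-3,5-dimethoxybenzene | COc1cc(Br)cc(OC)c1 | starting material
2 | 3,5-dimethoxybenzoyl chloride | COc1cc(cc(OC)c1)C(Cl)=O | starting material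
3 | (2-bromo-4,6-dimethoxyphenyl)(3,5-dimethoxyphenyl)methanone | COc1cc(OC)cc(c1)C(=O)c1c(Br)cc(OC)cc1OC | intermediate
4 | (2-bromo-4,6-dihydroxyphenyl)(3,5-dihydroxyphenyl)methanone | Oc1cc(O)cc(c1)C(=O)c1c(Br)cc(O)cc1O | intermediate
5 | [2-bromo-6-hydroxy-4-(methoxymethoxy)phenyl][3,5-bis(methoxymethoxy)phenyl]methanone | COCOc1cc(OCOC)cc(c1)C(=O)c1c(Br)cc(OCOC)cc1O | intermediate
6 | 4-(benzyloxy)benzyl chloride | ClCc1ccc(OCc2ccccc2)cc1 | starting material
7 | [2-{[4-(benzyloxy)phenyl]methoxy}-6-bromo-4-(methoxymethoxy)phenyl][3,5-bis(methoxymethoxy)phenyl]methanone | COCOc1cc(OCOC)cc(c1)C(=O)c1c(Br)cc(OCOC)cc1OCc1ccc(OCc2ccccc2)cc1 | intermediate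
8 | hydrazone of ketone 7 (mixture of C=N isomers) | COCOc1cc(OCOC)cc(c1)C(=NN)c1c(Br)cc(OCOC)cc1OCc1ccc(OCc2ccccc2)cc1 | intermediate
9 | diaryldiazomethane derived from 8 | COCOc1cc(OCOC)cc(c1)C(=[N+]=[N-])c1c(Br)cc(OCOC)cc1OCc1ccc(OCc2ccccc2)cc1 | intermediate
10 | (2S,3R)-2-[4-(benzyloxy)phenyl]-4-bromo-6-(methoxymethoxy)-3-[3,5-bis(methoxymethoxy)phenyl]-2,3-dihydro-1-benzofuran (2,3-cis) | Brc1cc(OCOC)cc2c1[C@@H](c1cc(OCOC)cc(OCOC)c1)[C@@H](c1ccc(OCc3ccccc3)cc1)O2 | intermediate
11 | (2R,3R)-2-[4-(benzyloxy)phenyl]-4-bromo-3-(3,5-dihydroxyphenyl)-2,3-dihydro-1-benzofuran-6-ol (2,3-trans) | Brc1cc(O)cc2c1[C@@H](c1cc(O)cc(O)c1)[C@H](c1ccc(OCc3ccccc3)cc1)O2 | intermediate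
12 | tris(pivalate) of 11: (2R,3R)-2-[4-(benzyloxy)phenyl]-4-bromo-3-[3,5-bis(pivaloyloxy)phenyl]-2,3-dihydro-1-benzofuran-6-yl pivalate | Brc1cc(OC(=O)C(C)(C)C)cc2c1[C@@H](c1cc(OC(=O)C(C)(C)C)cc(OC(=O)C(C)(C)C)c1)[C@H](c1ccc(OCc3ccccc3)cc1)O2 | intermediate
13 | 3,5-dichloro-4-hydroxybenzaldehyde | O=Cc1cc(Cl)c(O)c(Cl)c1 | starting material
14 | 2,6-dichloro-4-vinylphenol | C=Cc1cc(Cl)c(O)c(Cl)c1 | intermediate
15 | (2R,3R)-2-[4-(benzyloxy)phenyl]-4-[(E)-2-(3,5-dichloro-4-hydroxyphenyl)ethenyl]-3-[3,5-bis(pivaloyloxy)phenyl]-2,3-dihydro-1-benzofuran-6-yl pivalate | Oc1c(Cl)cc(/C=C/c2cc(OC(=O)C(C)(C)C)cc3c2[C@@H](c2cc(OC(=O)C(C)(C)C)cc(OC(=O)C(C)(C)C)c2)[C@H](c2ccc(OCc4ccccc4)cc2)O3)cc1Cl | intermediate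
16 | 1,3-bis(benzyloxy)-5-bromobenzene | Brc1cc(OCc2ccccc2)cc(OCc2ccccc2)c1 | starting material
17 | 4-{(E)-2-[3,5-bis(benzyloxy)phenyl]ethenyl}-2,6-dichlorophenol | Oc1c(Cl)cc(/C=C/c2cc(OCc3ccccc3)cc(OCc3ccccc3)c2)cc1Cl | intermediate
18 | bis(quinone methide): 4,4'-[(2S,3R)-butane-1,4-diylidene]bis(2,6-dichlorocyclohexa-2,5-dien-1-one) carrying the 3,5-bis(benzyloxy)phenyl ring A on C2 and the (2R,3R)-dihydrobenzofuran-4-yl group of 15 on C3 | O(Cc1ccccc1)c1cc(OCc2ccccc2)cc(c1)[C@@H](C=C1C=C(Cl)C(=O)C(Cl)=C1)[C@@H](C=C1C=C(Cl)C(=O)C(Cl)=C1)c1cc(OC(=O)C(C)(C)C)cc2c1[C@@H](c1cc(OC(=O)C(C)(C)C)cc(OC(=O)C(C)(C)C)c1)[C@H](c1ccc(OCc3ccccc3)cc1)O2 | intermediate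
19 | indanyl quinone methide: 1,2-trans-2,3-trans indane with the configuration of 20, 2,6-dichloro-p-quinone methide on C1, 3,5-dichloro-4-hydroxyphenyl on C3 | Oc1c(Cl)cc([C@H]2c3c(OCc4ccccc4)cc(OCc4ccccc4)cc3[C@@H](C=C3C=C(Cl)C(=O)C(Cl)=C3)[C@@H]2c2cc(OC(=O)C(C)(C)C)cc3c2[C@@H](c2cc(OC(=O)C(C)(C)C)cc(OC(=O)C(C)(C)C)c2)[C@H](c2ccc(OCc4ccccc4)cc2)O3)cc1Cl | intermediate
20 | (S)-(3,5-dichloro-4-hydroxyphenyl)[(1S,2R,3S)-4,6-bis(benzyloxy)-3-(3,5-dichloro-4-hydroxyphenyl)-2-{(2R,3R)-2-[4-(benzyloxy)phenyl]-3-[3,5-bis(pivaloyloxy)phenyl]-6-(pivaloyloxy)-2,3-dihydro-1-benzofuran-4-yl}-2,3-dihydro-1H-inden-1-yl]methanol | Oc1c(Cl)cc([C@H]2c3c(OCc4ccccc4)cc(OCc4ccccc4)cc3[C@@H]([C@H](O)c3cc(Cl)c(O)c(Cl)c3)[C@@H]2c2cc(OC(=O)C(C)(C)C)cc3c2[C@@H](c2cc(OC(=O)C(C)(C)C)cc(OC(=O)C(C)(C)C)c2)[C@H](c2ccc(OCc4ccccc4)cc2)O3)cc1Cl | intermediate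
21 | compound 20 with the three pivalates replaced by free phenols (same six configurations) | Oc1c(Cl)cc([C@H]2c3c(OCc4ccccc4)cc(OCc4ccccc4)cc3[C@@H]([C@H](O)c3cc(Cl)c(O)c(Cl)c3)[C@@H]2c2cc(O)cc3c2[C@@H](c2cc(O)cc(O)c2)[C@H](c2ccc(OCc4ccccc4)cc2)O3)cc1Cl | intermediate
22 | CNP0175860.1: (1S,2R,3S)-indane-4,6-diol with (S)-hydroxy(4-hydroxyphenyl)methyl on C1, the (2R,3R)-3-(3,5-dihydroxyphenyl)-6-hydroxy-2-(4-hydroxyphenyl)-2,3-dihydro-1-benzofuran-4-yl group on C2 and 4-hydroxyphenyl on C3 | Oc1ccc([C@H]2c3c(O)cc(O)cc3[C@@H]([C@H](O)c3ccc(O)cc3)[C@@H]2c2cc(O)cc3c2[C@@H](c2cc(O)cc(O)c2)[C@H](c2ccc(O)cc2)O3)cc1 | target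

**Total step count:** 14.
**Longest linear sequence:** 12 (steps 1–8, 10, 12, 13, 14).

**Steps most likely to fail**

Step 12. The addition of water to the surviving methide may show poor facial selectivity, so that the carbinol centre is not uniform. The fallback replaces substrate-controlled C–O bond formation by catalyst-controlled C–H bond formation. It sets out from 20 as obtained. Oxidation with DMP in CH2Cl2 at 0 °C should give the aryl indanyl ketone F1, in which C1 stays trans because that is the stable arrangement next to the carbonyl group. Asymmetric transfer hydrogenation with RuCl[(S,S)-TsDPEN](p-cymene) in HCO2H–Et3N should then set the (S)-carbinol and return to 20.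

Step 6. The second ortho substituent on the carbene carbon may erode the enantioselectivity of the insertion. The fallback gives up catalyst control in favour of a classical resolution. It sets out from 11 of insufficient enantiomeric purity. Esterification with (1S)-camphanic chloride (Et3N, DMAP, CH2Cl2) should give the tris(camphanate) F2, which is freed from its diastereomer by crystallisation or chromatography. Methanolysis (K2CO3, MeOH) then returns to enantiopure 11.

Step 14. The benzylic C–OH bond or the benzofuran C2–O bond may be hydrogenolysed while the slower C–Cl cleavage is still under way. The fallback separates the two reductions and takes the chlorine off with a homogeneous palladium hydride that does not touch benzylic C–O bonds. It sets out from 21. Pd(OAc)2, PCy3 and HCO2Na in DMF at 80 °C should give the chlorine-free tris(benzyl ether) F3. Mild transfer hydrogenolysis (10% Pd/C, 1,4-cyclohexadiene, EtOH, 23 °C) then comes back to the route at 22.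

**Further compounds**
F1 | step 12 | (3,5-dichloro-4-hydroxyphenyl) (1S,2R,3S)-indan-1-yl ketone corresponding to 20 | Oc1c(Cl)cc([C@H]2c3c(OCc4ccccc4)cc(OCc4ccccc4)cc3[C@@H](C(=O)c3cc(Cl)c(O)c(Cl)c3)[C@@H]2c2cc(OC(=O)C(C)(C)C)cc3c2[C@@H](c2cc(OC(=O)C(C)(C)C)cc(OC(=O)C(C)(C)C)c2)[C@H](c2ccc(OCc4ccccc4)cc2)O3)cc1Cl
F2 | step 6 | tris[(1S,4R)-camphanate] of (2R,3R)-11 | Brc1cc(OC(=O)[C@@]45CC[C@@](C)(C(=O)O4)C5(C)C)cc2c1[C@@H](c1cc(OC(=O)[C@@]45CC[C@@](C)(C(=O)O4)C5(C)C)cc(OC(=O)[C@@]45CC[C@@](C)(C(=O)O4)C5(C)C)c1)[C@H](c1ccc(OCc3ccccc3)cc1)O2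
F3 | step 14 | tris(benzyl ether) of the target (21 without chlorine) | Oc1ccc([C@H]2c3c(OCc4ccccc4)cc(OCc4ccccc4)cc3[C@@H]([C@H](O)c3ccc(O)cc3)[C@@H]2c2cc(O)cc3c2[C@@H](c2cc(O)cc(O)c2)[C@H](c2ccc(OCc4ccccc4)cc2)O3)cc1
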